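## Structural features

The target is an 18-membered macrocyclic bis(bibenzyl) made of four benzene rings joined in the cyclic order ring A–CH2CH2–ring B–O–ring C–CH2CH2–ring D–O–ring A. Ring A is 1,2,4-trisubstituted: C1 carries the ether oxygen to ring D, C2 the ethano bridge to ring B, and C4 a free hydroxyl para to C1. Ring B is a para-phenylene and ring D a meta-phenylene, each holding one bridge carbon and one ether oxygen. Ring C is 1,2,4-trisubstituted, with the aryloxy group from ring B, a free hydroxyl ortho to it, and the bridge para to that hydroxyl. There is no stereocentre, so every problem is one of constitution. The two phenols (one of them a catechol mono-aryl ether) make the rings electron-rich and oxidation-prone, and the four benzylic CH2 groups are the other sensitive sites; the diaryl ethers are robust. The real difficulties are the closure of the large ring at an electron-rich, ortho-substituted arene and the ortho placement of ether oxygen and bridge on ring A. The key step uses the fact that C1(O)–C2(CH2) of ring A is the O–C≡C–CH2 unit of an aryl alkynyl ether and that the C4 oxygen is para to C1, so that C3–C6 can come from methyl coumalate with its ester carbon on C4.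

## Logic of the disconnections

22 ⇒ 21. The O–CH3 bond on ring C is cut. The ring C hydroxyl is ortho to a diaryl ether oxygen and has to stay masked through copper chemistry, a Grignard addition and a peroxide oxidation; a methyl ether survives all of these. The forward step must cleave an alkyl aryl ether without touching diaryl ethers, which BBr3 does.

21 ⇒ 19 ⇒ 17. The C4–O bond of ring A is traced back to a C4–C bond, first as a dimethylcarbinol in 19 and then as the ester in 17. The cut is made there because the ring-forming step delivers carbon, not oxygen, at C4. The ester also keeps ring A from offering a second phenol during macrocyclisation. The forward demand is that the aryl group, not a methyl group, migrates from carbon to oxygen.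

17 ⇒ 16 ⇒ 15. The bond between the ring B oxygen and the ring C carbon is cut, which opens the 18-membered ring to the acyclic 16 and, one protecting group earlier, 15. Both ends can be carried through the ring A construction in masked form, as a silyl ether and an aryl bromide. The forward step is an intramolecular copper-mediated etherification that needs high dilution and must tolerate the ortho-methoxy group.

15 ⇒ 12 + 13. The C2–C3 and C1–C6 bonds of ring A are cut, so ring A falls apart into the two alkyne carbons of 12 and four ring carbons of 13. This is the main simplification: the ring D–O–ring A ether, the bridge at C2 and the C4 substituent are all placed by one cycloaddition and not by arene substitution. The forward step must be regioselective and 12 must survive the temperature needed.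

12 ⇒ 6 + 10. The O–C(sp) bond of the ynol ether is cut, giving a phenol and a 1,1-dibromoalkene. The forward coupling must take place at the vinylic bromide and leave the aryl bromide of 6 alone, and a dehydrobromination must follow.

10 ⇒ 9 ⇒ 8 ⇒ 7. The C=CBr2 bond goes back to the aldehyde 9, the aldehyde to the ester 8, and the silyl ether to the free phenol 7. These are functional-group changes only; the demand is a silyl group that lasts until after the cycloaddition.

6 ⇒ 5 ⇒ 2 + 3, and 2 ⇒ 1. The CH2–CH2 bond of the ring C–ring D bridge is taken back to an alkene and cut by a Wittig disconnection; the phosphonium salt comes from 1. The alkene must then be reduced without loss of the aryl bromide.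

## Other disconnections considered

Alternative 1: The ring A C2–CH2 bond is cut by reversing a 1,2-shift. The precursor is the 17-membered 4-aryloxy-4-alkylcyclohexa-2,5-dienone A2, whose quaternary carbon holds both the ring D oxygen and the CH2 arm. In the forward step acid (CF3CO2H or BF3·OEt2) protonates the carbonyl, the arm shifts to the neighbouring ring carbon, and proton loss aromatises ring A and expands the ring to 18 members. The product is the ring C monomethyl ether A1, which is the same compound as 21. A2 would be made from the open diphenol A3 by oxidative dearomatisation (PhI(OAc)2) with the ring D phenol as internal oxygen nucleophile.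
- In favour: ring A and its hydroxyl come from a plain para-alkylphenol, so no ester-to-phenol exchange is needed; on this point it is better than the chosen plan.
- In favour: the two carbons flanking the quaternary centre are equivalent, so the shift can lead to only one constitution; this equals the regiochemical security of the cycloaddition.
- Against: the formation of A2 asks a phenol, itself oxidisable, to add through oxygen to the para carbon of an oxidised phenol in a 17-membered closure at a quaternary centre.
- Against: in the shift the aryloxy group is a competent leaving group, so C–O heterolysis back to a phenoxonium or para-quinone methide competes with carbon migration.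
- Comparison: both plans have an undemonstrated step. Mechanistically the cycloaddition is steered by polarity alone, whereas the shift has a built-in fragmentation pathway. In step count Alternative 1 is likely shorter.

Alternative 2: The bond from the ring B oxygen to C1 of ring C is cut with ring C taken back to a cyclohexanone. The precursor is the 2-bromo-4-alkylcyclohexanone A5. In the forward step CsF frees the ring B phenoxide, which displaces the alpha-bromide and closes the 18-membered ring to the racemic cis 2-aryloxycyclohexanone A4. Dehydrogenative aromatisation (for example Pd(O2CCF3)2 under O2) would give the ring A methyl ether A6, and BBr3 the target.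
- In favour: a phenoxide displacement at an alpha-halo ketone is a fast, copper-free C–O bond formation; as a macrocyclisation it is better founded than the Ullmann closure of step 10.
- In favour: ring C emerges with its hydroxyl free, and the stereocentres of A4 disappear on aromatisation.
- Against: the alpha-bromoketone faces fluoride and phenoxide, so Favorskii rearrangement, elimination and epimerisation compete, and only conformers with an axial C–Br bond react well.
- Against: the dehydrogenation must remove two equivalents of H2 next to four benzylic CH2 groups.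
- Against: the 4-(2-arylethyl)cyclohexanone needs redox steps that an aromatic aldehyde does not.
- Comparison: both plans take one trisubstituted ring from non-aromatic atoms, ring A early in the chosen plan and ring C at the end here. The step count is about equal or slightly worse.

Alternative 3: Both aryl–carbon bonds of the ring C–ring D bridge are cut after taking the bridge back to an E-alkene. The precursors are the acyclic dibromide A8 and (E)-1,2-bis(tributylstannyl)ethene A9. In the forward step Pd(PPh3)4 (zerovalent palladium) couples A9 twice, the second time intramolecularly, to give the macrocyclic E-stilbene dimethyl ether A7. Hydrogenation (H2, Pd/C) to A10 and double demethylation with BBr3 would finish.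
- In favour: the plan is convergent, needs no de novo ring and no ester-to-phenol exchange, and has only two steps after the key step; its step economy is better than that of the chosen plan.
- In favour: oxidative addition of zerovalent palladium to aryl bromides is more dependable than copper-mediated etherification.
- Against: the first coupling is intermolecular and slow at the dilution the second one needs, so oligomers and doubly vinylated open-chain products are expected.
- Against: the ring C bromide para to methoxy is the slower partner, the rigid E-alkene between two meta-linked rings adds strain at closure, and stoichiometric tin must be removed.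
- Comparison: A8 still requires the ortho oxygen/bridge pattern of ring A from classical arene chemistry, which the chosen plan avoids. The chosen plan spreads its risk over two steps (cycloaddition and Ullmann closure), whereas Alternative 3 concentrates it in one.

Key step: step 8

Assumption: the Wittig products are carried on as E/Z mixtures because the next reduction removes the alkene geometry; their SMILES carry no alkene descriptor.

Remark: copper-catalysed coupling of a phenol with a 1,1-dibromoalkene stops at the bromo enol ether, so step 7 includes a dehydrobromination with t-BuOK. The ring B phenol is carried as a triisopropylsilyl ether, which resists hot K3PO4, phenoxide and t-BuOK better than a tert-butyldimethylsilyl ether.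

## Route

Step 1
Reactants: 1 3-(hydroxymethyl)phenol
Product: 2 [(3-hydroxyphenyl)methyl]triphenylphosphonium bromide
Conditions: PPh3·HBr, MeCN, reflux
Reagents that add atoms: triphenylphosphine hydrobromide, [Br-].[PH+](c1ccccc1)(c1ccccc1)c1ccccc1
Why: HBr turns the benzylic alcohol into the benzyl bromide in the flask and PPh3 quaternises it (SN2), a one-flask phosphonium salt formation in which the phenol needs no protection.

Step 2
Reactants: 2 [(3-hydroxyphenyl)methyl]triphenylphosphonium bromide; 3 3-bromo-4-methoxybenzaldehyde
Product: 5 3-[2-(3-bromo-4-methoxyphenyl)ethenyl]phenol (E/Z mixture), via potassium phenolate ylide 4 (not isolated)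
Conditions: t-BuOK (2.2 equiv), THF, 0 °C; then 3, 0 °C to rt; 1 M HCl
Reagents that add atoms: none
Why: Wittig olefination with a semi-stabilised benzylic ylide; the second equivalent of base holds the phenol as its phenolate, which is meta to the ylide carbon and does not disturb it.

Step 3
Reactants: 5 3-[2-(3-bromo-4-methoxyphenyl)ethenyl]phenol (E/Z mixture)
Product: 6 3-[2-(3-bromo-4-methoxyphenyl)ethyl]phenol
Conditions: TsNHNH2, NaOAc, THF/H2O, reflux
Reagents that add atoms: none
Why: Diimide reduction: diimide from thermal fragmentation of the sulfonyl hydrazide transfers H2 to the alkene in a concerted step and leaves the aryl C–Br bond intact, which hydrogenation over palladium would put at risk.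

Step 4
Reactants: 7 methyl 3-(4-hydroxyphenyl)propanoate
Product: 8 methyl 3-{4-[tri(propan-2-yl)silyloxy]phenyl}propanoate
Conditions: TIPSCl, imidazole, DMF, rt
Reagents that add atoms: chlorotri(propan-2-yl)silane, CC(C)[Si](Cl)(C(C)C)C(C)C
Why: Imidazole-promoted O-silylation of the phenol; the bulky silyl ether is chosen for its resistance to basic oxygen nucleophiles and is still cleaved by fluoride.

Step 5
Reactants: 8 methyl 3-{4-[tri(propan-2-yl)silyloxy]phenyl}propanoate
Product: 9 3-{4-[tri(propan-2-yl)silyloxy]phenyl}propanal
Conditions: i-Bu2AlH (1.05 equiv), CH2Cl2, −78 °C; MeOH, then aq. KNa tartrate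
Reagents that add atoms: none
Why: Partial reduction of an ester with i-Bu2AlH; the tetrahedral aluminium hemiacetal persists at −78 °C and releases the aldehyde only on work-up.

Step 6
Reactants: 9 3-{4-[tri(propan-2-yl)silyloxy]phenyl}propanal
Product: 10 [4-(4,4-dibromobut-3-en-1-yl)phenoxy]tri(propan-2-yl)silane
Conditions: CBr4, PPh3, CH2Cl2, 0 °C
Reagents that add atoms: tetrabromomethane, BrC(Br)(Br)Br
Why: Ramirez dibromo-olefination (first stage of the Corey–Fuchs sequence): the ylide Ph3P=CBr2 formed from PPh3 and CBr4 reacts with the aldehyde in a Wittig reaction.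

Step 7
Reactants: 6 3-[2-(3-bromo-4-methoxyphenyl)ethyl]phenol; 10 [4-(4,4-dibromobut-3-en-1-yl)phenoxy]tri(propan-2-yl)silane
Product: 12 {4-[4-{3-[2-(3-bromo-4-methoxyphenyl)ethyl]phenoxy}but-3-yn-1-yl]phenoxy}tri(propan-2-yl)silane, via Z-bromo enol ether 11 (not isolated)
Conditions: CuI (10 mol%), 2,2'-bipyridine (20 mol%), K3PO4, toluene, 110 °C; then t-BuOK, 1,4-dioxane, rt
Reagents that add atoms: none
Why: Copper-catalysed Ullmann-type C(sp2)–O coupling at the bromide trans to the chain gives the Z bromo enol ether, whose remaining bromide is anti to the vinylic hydrogen and leaves by E2 with t-BuOK. The vinylic dibromide should undergo oxidative addition much faster than the electron-rich ortho-methoxy aryl bromide of 6, which is the basis of the chemoselectivity.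

Step 8
Reactants: 12 {4-[4-{3-[2-(3-bromo-4-methoxyphenyl)ethyl]phenoxy}but-3-yn-1-yl]phenoxy}tri(propan-2-yl)silane; 13 methyl coumalate (methyl 2-oxo-2H-pyran-5-carboxylate)
Product: 15 methyl 4-{3-[2-(3-bromo-4-methoxyphenyl)ethyl]phenoxy}-3-(2-{4-[tri(propan-2-yl)silyloxy]phenyl}ethyl)benzoate, via bicyclic lactone adduct 14 (not isolated)
Conditions: 13 (2 equiv), toluene, sealed tube, 130 °C
Reagents that add atoms: none
Why: Proposed new method: the electron-poor 2-pyrone 13 is the 4π component (its C3–C6) and the aryl alkynyl ether 12 the electron-rich 2π component of an inverse-electron-demand [4+2] cycloaddition; the alkyne carbon remote from oxygen, made nucleophilic by the oxygen lone pair, bonds first to C6 of 13 (the terminus conjugated with both carbonyl groups) and the oxygen-bearing carbon then closes onto C3. The 2-oxabicyclo[2.2.2]octadienone 14 loses CO2 by a retro-[4+2] driven by aromatisation, so ring A is closed by an intermolecular cycloaddition–cycloreversion pair that forms its C2–C3 and C1–C6 bonds, not by a chain cyclisation. The closest known reactions are the thermal benzannulations of methyl coumalate with ynamines, alkoxyalkynes, enol ethers and ketene acetals, which give para-donor benzoates by the same polarity matching; an internal aryl alkynyl ether is a weaker donor and has not been shown as the 2π partner, and this is the new element. No stereocentre is created, since the two bridgehead centres of 14 vanish with the loss of CO2. The selectivity needed is regiochemical (aryloxy para and not meta to the ester) and rests on the matched polarisation of the two partners, the oxygen lone pair of 12 outweighing the weak alkyl donor; the aryl group on oxygen has no hydrogen for a retro-ene loss of ketene, so 12 should tolerate the heating. The silyl ether, the aryl bromide and the methyl ether are spectators under neutral thermal conditions.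

Step 9
Reactants: 15 methyl 4-{3-[2-(3-bromo-4-methoxyphenyl)ethyl]phenoxy}-3-(2-{4-[tri(propan-2-yl)silyloxy]phenyl}ethyl)benzoate
Product: 16 methyl 4-{3-[2-(3-bromo-4-methoxyphenyl)ethyl]phenoxy}-3-[2-(4-hydroxyphenyl)ethyl]benzoate
Conditions: Bu4NF, AcOH, THF, 0 °C to rt
Reagents that add atoms: none
Why: Fluoride-induced cleavage of the aryl silyl ether, driven by the Si–F bond; acetic acid buffers the phenoxide so that the methyl ester is not hydrolysed.

Step 10
Reactants: 16 methyl 4-{3-[2-(3-bromo-4-methoxyphenyl)ethyl]phenoxy}-3-[2-(4-hydroxyphenyl)ethyl]benzoate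
Product: 17 macrocyclic methyl ester (the 18-membered ring of the target with CO2CH3 at C4 of ring A and OCH3 on ring C)
Conditions: CuI (30 mol%), N,N-dimethylglycine, Cs2CO3, 1,4-dioxane, 100 °C, 0.002 M, slow addition
Reagents that add atoms: none
Why: Intramolecular Ullmann diaryl ether synthesis with an amino acid ligand: the caesium phenoxide of ring B couples with the ring C bromide through a monovalent/trivalent copper cycle and closes the 18-membered ring under high dilution; the ortho-methoxy group can assist by coordinating copper.

Step 11
Reactants: 17 macrocyclic methyl ester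
Product: 19 macrocyclic tertiary alcohol (ring A C4 carries C(CH3)2OH; ring C OCH3), via macrocyclic methyl ketone 18 (not isolated)
Conditions: CH3MgBr (4 equiv), THF, 0 °C to rt; aq. NH4Cl
Reagents that add atoms: methylmagnesium bromide, C[Mg]Br
Why: Double Grignard addition to the ester by way of the ketone; no other group in 17 is electrophilic towards the reagent.

Step 12
Reactants: 19 macrocyclic tertiary alcohol
Product: 21 target ring C monomethyl ether (ring A C4 OH; ring C OCH3), via tertiary hydroperoxide 20 (not isolated)
Conditions: H2O2 (30% aq.), BF3·OEt2, CH2Cl2, 0 °C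
Reagents that add atoms: hydrogen peroxide, OO
Why: Hock-type oxidative cleavage: BF3·OEt2 ionises the tertiary benzylic alcohol, H2O2 traps the cation as the hydroperoxide, and acid-induced 1,2-shift of the aryl group from carbon to oxygen followed by hydrolysis of the hemiketal gives the phenol and acetone. The para-aryloxy-substituted ring migrates in preference to methyl.

Step 13
Reactants: 21 target ring C monomethyl ether
Product: 22 target (CNP0135015.0)
Conditions: BBr3, CH2Cl2, −78 °C to rt; H2O
Reagents that add atoms: none
Why: Lewis acid-mediated O-demethylation: BBr3 binds the anisole oxygen and bromide attacks the methyl carbon (SN2); the diaryl ethers offer no alkyl carbon and survive.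

## Compound list

1 | 3-(hydroxymethyl)phenol | OCc1cccc(O)c1 | starting material
2 | [(3-hydroxyphenyl)methyl]triphenylphosphonium bromide | Oc1cccc(C[P+](c2ccccc2)(c2ccccc2)c2ccccc2)c1.[Br-] | intermediate
3 | 3-bromo-4-methoxybenzaldehyde | COc1ccc(C=O)cc1Br | starting material
4 | potassium 3-[(triphenyl-λ5-phosphanylidene)methyl]phenolate | [K+].[O-]c1cccc(C=P(c2ccccc2)(c2ccccc2)c2ccccc2)c1 | intermediate
5 | 3-[2-(3-bromo-4-methoxyphenyl)ethenyl]phenol (E/Z mixture) | COc1ccc(C=Cc2cccc(O)c2)cc1Br | intermediate
6 | 3-[2-(3-bromo-4-methoxyphenyl)ethyl]phenol | COc1ccc(CCc2cccc(O)c2)cc1Br | intermediate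
7 | methyl 3-(4-hydroxyphenyl)propanoate | COC(=O)CCc1ccc(O)cc1 | starting material
8 | methyl 3-{4-[tri(propan-2-yl)silyloxy]phenyl}propanoate | COC(=O)CCc1ccc(O[Si](C(C)C)(C(C)C)C(C)C)cc1 | intermediate
9 | 3-{4-[tri(propan-2-yl)silyloxy]phenyl}propanal | O=CCCc1ccc(O[Si](C(C)C)(C(C)C)C(C)C)cc1 | intermediate
10 | [4-(4,4-dibromobut-3-en-1-yl)phenoxy]tri(propan-2-yl)silane | BrC(Br)=CCCc1ccc(O[Si](C(C)C)(C(C)C)C(C)C)cc1 | intermediate
11 | {4-[(3Z)-4-bromo-4-{3-[2-(3-bromo-4-methoxyphenyl)ethyl]phenoxy}but-3-en-1-yl]phenoxy}tri(propan-2-yl)silane | COc1ccc(CCc2cccc(O/C(Br)=C/CCc3ccc(O[Si](C(C)C)(C(C)C)C(C)C)cc3)c2)cc1Br | intermediate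
12 | {4-[4-{3-[2-(3-bromo-4-methoxyphenyl)ethyl]phenoxy}but-3-yn-1-yl]phenoxy}tri(propan-2-yl)silane | COc1ccc(CCc2cccc(OC#CCCc3ccc(O[Si](C(C)C)(C(C)C)C(C)C)cc3)c2)cc1Br | intermediate
13 | methyl coumalate (methyl 2-oxo-2H-pyran-5-carboxylate) | COC(=O)C1=COC(=O)C=C1 | starting material
14 | methyl 8-{3-[2-(3-bromo-4-methoxyphenyl)ethyl]phenoxy}-3-oxo-7-(2-{4-[tri(propan-2-yl)silyloxy]phenyl}ethyl)-2-oxabicyclo[2.2.2]octa-5,7-diene-6-carboxylate (racemic; the two bridgehead centres are tied to each other by the bicycle) | O=C1OC2C(C(=O)OC)=CC1C(Oc1cccc(CCc3ccc(OC)c(Br)c3)c1)=C2CCc1ccc(O[Si](C(C)C)(C(C)C)C(C)C)cc1 | intermediate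
15 | methyl 4-{3-[2-(3-bromo-4-methoxyphenyl)ethyl]phenoxy}-3-(2-{4-[tri(propan-2-yl)silyloxy]phenyl}ethyl)benzoate | COC(=O)c1ccc(Oc2cccc(CCc3ccc(OC)c(Br)c3)c2)c(CCc2ccc(O[Si](C(C)C)(C(C)C)C(C)C)cc2)c1 | intermediate
16 | methyl 4-{3-[2-(3-bromo-4-methoxyphenyl)ethyl]phenoxy}-3-[2-(4-hydroxyphenyl)ethyl]benzoate | COC(=O)c1ccc(Oc2cccc(CCc3ccc(OC)c(Br)c3)c2)c(CCc2ccc(O)cc2)c1 | intermediate
17 | macrocyclic methyl ester (target skeleton; ring A C4 CO2CH3; ring C OCH3) | COC(=O)c1ccc2c(c1)CCc1ccc(cc1)Oc1cc(ccc1OC)CCc1cccc(c1)O2 | intermediate
18 | macrocyclic methyl ketone (ring A C4 COCH3; ring C OCH3) | CC(=O)c1ccc2c(c1)CCc1ccc(cc1)Oc1cc(ccc1OC)CCc1cccc(c1)O2 | intermediate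
19 | macrocyclic tertiary alcohol (ring A C4 C(CH3)2OH; ring C OCH3) | CC(C)(O)c1ccc2c(c1)CCc1ccc(cc1)Oc1cc(ccc1OC)CCc1cccc(c1)O2 | intermediate
20 | macrocyclic tertiary hydroperoxide (ring A C4 C(CH3)2OOH; ring C OCH3) | CC(C)(OO)c1ccc2c(c1)CCc1ccc(cc1)Oc1cc(ccc1OC)CCc1cccc(c1)O2 | intermediate
21 | target ring C monomethyl ether (ring A C4 OH; ring C OCH3) | Oc1ccc2c(c1)CCc1ccc(cc1)Oc1cc(ccc1OC)CCc1cccc(c1)O2 | intermediate
22 | CNP0135015.0 (macrocyclic bis(bibenzyl) diphenol) | Oc1ccc2c(c1)CCc1ccc(cc1)Oc1cc(ccc1O)CCc1cccc(c1)O2 | target

## Step count and least certain steps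

Total: 13 steps. Longest linear sequence: 10 steps (steps 1–3 and 7–13; the branch through steps 4–6 and 7–13 is equally long).

Step 8 (key step, labelled as a proposed new method). The aryloxy group makes 12 a weaker donor than the amino- and alkoxy-alkynes known in this benzannulation. The cycloaddition may therefore be slower than thermal dimerisation or decomposition of 13 and degradation of 12. A weaker polarisation could also erode the regiocontrol. The fallback uses known chemistry, sets out from 6 and comes back at 16, and bypasses steps 4 to 9.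
- Nucleophilic aromatic substitution of 6 on commercial methyl 4-fluoro-3-formylbenzoate (K2CO3, DMF, 80 °C) gives methyl 4-{3-[2-(3-bromo-4-methoxyphenyl)ethyl]phenoxy}-3-formylbenzoate F1.
- The salt [(4-hydroxyphenyl)methyl]triphenylphosphonium bromide F2 is made from 4-(hydroxymethyl)phenol and PPh3·HBr as in step 1.
- Wittig reaction of F1 with F2 (K2CO3, 18-crown-6, CH2Cl2, reflux) gives methyl 4-{3-[2-(3-bromo-4-methoxyphenyl)ethyl]phenoxy}-3-[2-(4-hydroxyphenyl)ethenyl]benzoate F3 as an E/Z mixture.
- Diimide reduction of F3 as in step 3 gives 16.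
- This detour is not longer than the main line, but it sets the ring A pattern by arene substitution and not by ring construction.

Step 7. Copper may also insert into the aryl bromide of 6 and start oligomerisation through diaryl ether formation. The silyl group may migrate between phenoxides at 110 °C. t-BuOK may isomerise the propargylic position of 12 to an allenyl ether, and the ynol ether may hydrate during isolation. The fallback sets out from 6 and comes back at 12; it forms the alkyne by elimination from an enol triflate.
- Commercial 4-(4-hydroxyphenyl)butan-2-one is silylated (TIPSCl, imidazole) to 4-{4-[tri(propan-2-yl)silyloxy]phenyl}butan-2-one F4.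
- Kinetic enolisation on the methyl side (LiN(i-Pr)2, THF, −78 °C; Me3SiCl) gives trimethyl[(4-{4-[tri(propan-2-yl)silyloxy]phenyl}but-1-en-2-yl)oxy]silane F5.
- NBS (THF, 0 °C) gives 1-bromo-4-{4-[tri(propan-2-yl)silyloxy]phenyl}butan-2-one F6.
- Williamson alkylation of 6 with F6 (K2CO3, acetone, rt) gives 1-{3-[2-(3-bromo-4-methoxyphenyl)ethyl]phenoxy}-4-{4-[tri(propan-2-yl)silyloxy]phenyl}butan-2-one F7.
- LiN(SiMe3)2 and PhNTf2 (THF, −78 °C) deprotonate the more acidic OCH2 group and trap the chelated enolate as (1Z)-1-{3-[2-(3-bromo-4-methoxyphenyl)ethyl]phenoxy}-4-{4-[tri(propan-2-yl)silyloxy]phenyl}but-1-en-2-yl trifluoromethanesulfonate F8.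
- t-BuOK (THF, −78 to 0 °C) eliminates triflate anti to the vinylic hydrogen and gives 12.

Step 10. Oxidative addition of copper to the electron-rich, ortho-substituted bromide is slow, so intermolecular etherification to dimers and oligomers and reductive loss of bromine can overtake ring closure. The fallback sets out from 16 and comes back at 17; it reverses the role of the ring C carbon from halide to boron.
- Miyaura borylation of 16 (Pd(dppf)Cl2, bis(pinacolato)diboron, KOAc, 1,4-dioxane, 90 °C) gives methyl 3-[2-(4-hydroxyphenyl)ethyl]-4-(3-{2-[4-methoxy-3-(4,4,5,5-tetramethyl-1,3,2-dioxaborolan-2-yl)phenyl]ethyl}phenoxy)benzoate F9.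
- Oxidative Chan–Lam–Evans etherification of F9 (Cu(OAc)2, pyridine, B(OH)3, 4 Å molecular sieves, MeCN, air, high dilution) closes the ring to 17 at divalent copper under milder conditions.

Step 12. The cumyl-type cation may alkylate one of the neighbouring electron-rich rings across the macrocycle or lose a proton to an isopropenyl arene. Acidic peroxide may also hydroxylate or over-oxidise the anisole and diaryl ether rings. The fallback sets out from 17 and comes back at 21; it replaces the cation by a Baeyer–Villiger-type oxidation.
- Reduction of 17 (i-Bu2AlH, CH2Cl2, −78 to 0 °C) gives the macrocyclic benzylic alcohol F10 (ring A C4 CH2OH).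
- MnO2 (CH2Cl2) gives the macrocyclic aldehyde F11 (ring A C4 CHO).
- mCPBA (CH2Cl2, NaHCO3) inserts oxygen with migration of the para-aryloxy ring and gives the macrocyclic aryl formate F12 (ring A C4 OCHO).
- Methanolysis (K2CO3, MeOH) gives 21.

## Further compounds

F1 | step 8 | methyl 4-{3-[2-(3-bromo-4-methoxyphenyl)ethyl]phenoxy}-3-formylbenzoate | COC(=O)c1ccc(Oc2cccc(CCc3ccc(OC)c(Br)c3)c2)c(C=O)c1
F2 | step 8 | [(4-hydroxyphenyl)methyl]triphenylphosphonium bromide | Oc1ccc(C[P+](c2ccccc2)(c2ccccc2)c2ccccc2)cc1.[Br-]
F3 | step 8 | methyl 4-{3-[2-(3-bromo-4-methoxyphenyl)ethyl]phenoxy}-3-[2-(4-hydroxyphenyl)ethenyl]benzoate (E/Z mixture) | COC(=O)c1ccc(Oc2cccc(CCc3ccc(OC)c(Br)c3)c2)c(C=Cc2ccc(O)cc2)c1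
F4 | step 7 | 4-{4-[tri(propan-2-yl)silyloxy]phenyl}butan-2-one | CC(=O)CCc1ccc(O[Si](C(C)C)(C(C)C)C(C)C)cc1
F5 | step 7 | trimethyl[(4-{4-[tri(propan-2-yl)silyloxy]phenyl}but-1-en-2-yl)oxy]silane | C=C(CCc1ccc(O[Si](C(C)C)(C(C)C)C(C)C)cc1)O[Si](C)(C)C
F6 | step 7 | 1-bromo-4-{4-[tri(propan-2-yl)silyloxy]phenyl}butan-2-one | BrCC(=O)CCc1ccc(O[Si](C(C)C)(C(C)C)C(C)C)cc1
F7 | step 7 | 1-{3-[2-(3-bromo-4-methoxyphenyl)ethyl]phenoxy}-4-{4-[tri(propan-2-yl)silyloxy]phenyl}butan-2-one | COc1ccc(CCc2cccc(OCC(=O)CCc3ccc(O[Si](C(C)C)(C(C)C)C(C)C)cc3)c2)cc1Br
F8 | step 7 | (1Z)-1-{3-[2-(3-bromo-4-methoxyphenyl)ethyl]phenoxy}-4-{4-[tri(propan-2-yl)silyloxy]phenyl}but-1-en-2-yl trifluoromethanesulfonate | COc1ccc(CCc2cccc(O/C=C(/CCc3ccc(O[Si](C(C)C)(C(C)C)C(C)C)cc3)OS(=O)(=O)C(F)(F)F)c2)cc1Br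
F9 | step 10 | methyl 3-[2-(4-hydroxyphenyl)ethyl]-4-(3-{2-[4-methoxy-3-(4,4,5,5-tetramethyl-1,3,2-dioxaborolan-2-yl)phenyl]ethyl}phenoxy)benzoate | COC(=O)c1ccc(Oc2cccc(CCc3ccc(OC)c(B4OC(C)(C)C(C)(C)O4)c3)c2)c(CCc2ccc(O)cc2)c1
F10 | step 12 | macrocyclic benzylic alcohol (ring A C4 CH2OH; ring C OCH3) | OCc1ccc2c(c1)CCc1ccc(cc1)Oc1cc(ccc1OC)CCc1cccc(c1)O2
F11 | step 12 | macrocyclic aldehyde (ring A C4 CHO; ring C OCH3) | O=Cc1ccc2c(c1)CCc1ccc(cc1)Oc1cc(ccc1OC)CCc1cccc(c1)O2
F12 | step 12 | macrocyclic aryl formate (ring A C4 OCHO; ring C OCH3) | O=COc1ccc2c(c1)CCc1ccc(cc1)Oc1cc(ccc1OC)CCc1cccc(c1)O2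
A1 | alternative 1 | target ring C monomethyl ether (same compound as 21) | Oc1ccc2c(c1)CCc1ccc(cc1)Oc1cc(ccc1OC)CCc1cccc(c1)O2
A2 | alternative 1 | 17-membered 4-aryloxy-4-alkylcyclohexa-2,5-dienone macrocycle (quinol ether) | O=C1C=CC2(C=C1)CCc1ccc(cc1)Oc1cc(ccc1OC)CCc1cccc(c1)O2
A3 | alternative 1 | 4-[2-(4-{5-[2-(3-hydroxyphenyl)ethyl]-2-methoxyphenoxy}phenyl)ethyl]phenol | Oc1ccc(CCc2ccc(Oc3cc(CCc4cccc(O)c4)ccc3OC)cc2)cc1
A4 | alternative 2 | macrocyclic 2-aryloxycyclohexanone (racemic, cis) | O=C1CC[C@H]2C[C@@H]1Oc1ccc(cc1)CCc1cc(OC)ccc1Oc1cccc(c1)CC2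
A5 | alternative 2 | 2-bromo-4-{2-[3-(2-{2-[4-(tert-butyldimethylsilyloxy)phenyl]ethyl}-4-methoxyphenoxy)phenyl]ethyl}cyclohexan-1-one (racemic diastereomer mixture) | O=C1CCC(CCc2cccc(Oc3ccc(OC)cc3CCc3ccc(O[Si](C)(C)C(C)(C)C)cc3)c2)CC1Br
A6 | alternative 2 | target ring A monomethyl ether | COc1ccc2c(c1)CCc1ccc(cc1)Oc1cc(ccc1O)CCc1cccc(c1)O2
A7 | alternative 3 | macrocyclic E-stilbene dimethyl ether | COc1ccc2c(c1)CCc1ccc(cc1)Oc1cc(ccc1OC)/C=C/c1cccc(c1)O2
A8 | alternative 3 | 4-bromo-2-(4-{2-[2-(3-bromophenoxy)-5-methoxyphenyl]ethyl}phenoxy)-1-methoxybenzene | COc1ccc(Oc2cccc(Br)c2)c(CCc2ccc(Oc3cc(Br)ccc3OC)cc2)c1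
A9 | alternative 3 | (E)-1,2-bis(tributylstannyl)ethene | CCCC[Sn](CCCC)(CCCC)/C=C/[Sn](CCCC)(CCCC)CCCC
A10 | alternative 3 | target dimethyl ether | COc1ccc2c(c1)CCc1ccc(cc1)Oc1cc(ccc1OC)CCc1cccc(c1)O2
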